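**Retrosynthetic overview**
- The target is reached by one global O-dealkylation (benzyl, MOM and the central 3′-methyl ether) of a protected (3R)-isoflavan.
- Ring C and the C3–C1′ bond are made together in the key step: an anodically triggered dehydrative phenonium relay. Ring B shifts onto the carbinol carbon with inversion, and ring A closes on the neighbouring CH2 (C4–C4a bond).
- The cascade substrate, a (2R)-1-aryloxy-3-arylpropan-2-ol, comes from opening an (R)-aryl glycidyl ether with the ortho-lithiated ring B arene. The glycidyl ether is made from the ring A phenol and (S)-epichlorohydrin, the only source of chirality.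
- The ring B arene comes from 2,3-dimethoxyphenol by O-prenylation, aromatic Claisen rearrangement (installs the 1,1-dimethylallyl group) and MOM protection.
- Rings A and B are bought as benzenes; ring C is the only ring formed, in the key step.

Assumption: the configuration drawn in the target SMILES is (3R).

**Route**

Step 1
Reactants: 1 2,3-dimethoxyphenol; 2 prenyl bromide (1-bromo-3-methylbut-2-ene)
Product: 3 1,2-dimethoxy-3-[(3-methylbut-2-en-1-yl)oxy]benzene
Conditions: K2CO3, acetone, reflux
Reagents that add atoms: none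
Why: Williamson ether synthesis; the phenoxide of the only free OH displaces the primary allylic bromide (SN2), so no regiochemical question arises.

Step 2
Reactants: 3 1,2-dimethoxy-3-[(3-methylbut-2-en-1-yl)oxy]benzene
Product: 5 2,3-dimethoxy-6-(2-methylbut-3-en-2-yl)phenol, via ortho-dienone 4 (not isolated)
Conditions: PhNEt2, 185 °C, sealed tube, stopped at full conversion
Reagents that add atoms: none
Why: Aromatic ortho-Claisen rearrangement; the [3,3] shift delivers the dimethyl-substituted allyl terminus to C6, the only unsubstituted ortho carbon, and dienone 4 tautomerises to the phenol, giving the 1,1-dimethylallyl group directly.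

Step 3
Reactants: 5 2,3-dimethoxy-6-(2-methylbut-3-en-2-yl)phenol
Product: 6 1,2-dimethoxy-3-(methoxymethoxy)-4-(2-methylbut-3-en-2-yl)benzene
Conditions: NaH, MOMCl, DMF, 0 °C → rt
Reagents that add atoms: chloromethyl methyl ether (MOMCl), COCCl
Why: Williamson-type O-alkylation of the hindered sodium phenoxide; MOM survives n-BuLi, has no free ortho position to direct lithiation elsewhere, and is cleaved by BCl3 at the end.

Step 4
Reactants: 7 3-(benzyloxy)phenol; 8 (S)-epichlorohydrin
Product: 10 (2R)-2-{[3-(benzyloxy)phenoxy]methyl}oxirane, via chlorohydrin 9 (not isolated)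
Conditions: CsF, DMF, 50 °C
Reagents that add atoms: none
Why: Fluoride-assisted glycidylation; the phenol opens the epoxide of 8 at its CH2 terminus and chlorohydrin 9 recloses by displacing chloride, so the C–O bond of the stereocentre is never broken and, because the two CH2 groups exchange roles, (S)-8 gives (R)-10.

Step 5
Reactants: 6 1,2-dimethoxy-3-(methoxymethoxy)-4-(2-methylbut-3-en-2-yl)benzene; 10 (2R)-2-{[3-(benzyloxy)phenoxy]methyl}oxirane
Product: 12 (2R)-1-[3-(benzyloxy)phenoxy]-3-[2,3-dimethoxy-4-(methoxymethoxy)-5-(2-methylbut-3-en-2-yl)phenyl]propan-2-ol, via aryllithium 11 (not isolated)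
Conditions: n-BuLi, THF, 0 °C → rt; then 10, BF3·OEt2, −78 °C; aq. NH4Cl
Reagents that add atoms: none
Why: Methoxy-directed ortho-lithiation occurs at the only ring CH next to an OMe (the other CH is flanked by the quaternary carbon), and the aryllithium opens the BF3-activated epoxide at its CH2 terminus (SN2), leaving the stereocentre untouched, so 12 is (2R).

Step 6
Reactants: 12 (2R)-1-[3-(benzyloxy)phenoxy]-3-[2,3-dimethoxy-4-(methoxymethoxy)-5-(2-methylbut-3-en-2-yl)phenyl]propan-2-ol
Product: 15 (3R)-7-(benzyloxy)-3-[2,3-dimethoxy-4-(methoxymethoxy)-5-(2-methylbut-3-en-2-yl)phenyl]chromane, via alkoxyphosphonium triflate 13 (not isolated), via phenonium triflate 14 (not isolated)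
Conditions: PPh3 (1.5 equiv), 2,6-lutidinium triflate (0.1 M), CH2Cl2, graphite anode/Pt cathode, undivided cell, 3 mA cm−2, 2.1 F mol−1, rt; then HFIP (25 vol %), 40 °C
Reagents that add atoms: none
Why: Proposed new method: anodic two-electron oxidation of PPh3 (which oxidises about 0.3 V below either alkoxyarene and far below the terminal alkene) in the presence of the secondary alcohol gives alkoxytriphenylphosphonium ion 13, the phosphoranyl radical being oxidised at the electrode before it can fragment; electron-rich ring B then expels Ph3P=O from the back side to give the spirocyclopropyl phenonium ion 14 with inversion at the carbinol carbon, and ring A attacks the unsubstituted cyclopropane carbon in a 6-endo Friedel–Crafts alkylation para to its benzyloxy group, so ring B ends on C3 with clean inversion ((2R)-alcohol to (3R)-isoflavan) and ring C closes in the same operation; the closest known reactions are the anodic formation of alkoxyphosphonium salts from alcohols and PPh3 followed by substitution with inversion, phenonium (1,2-aryl shift) rearrangements of activated β-aryl alcohols, and the Lewis-acid cyclialkylation of aryl glycidyl ethers to 3-chromanols, whose endo selectivity is the model for the ring closure.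

Step 7
Reactants: 15 (3R)-7-(benzyloxy)-3-[2,3-dimethoxy-4-(methoxymethoxy)-5-(2-methylbut-3-en-2-yl)phenyl]chromane
Product: 16 (3R)-3-[3,4-dihydroxy-2-methoxy-5-(2-methylbut-3-en-2-yl)phenyl]chroman-7-ol (target)
Conditions: BCl3 (6 equiv), C6HMe5 (4 equiv), CH2Cl2, −78 → 0 °C; MeOH, then aq. NaHCO3
Reagents that add atoms: none
Why: Lewis-acid ether cleavage; BCl3 with pentamethylbenzene as cation scavenger removes the aryl benzyl and MOM ethers at −78 °C without touching the alkene, and on warming the boron bound to the freed 4′-oxygen cleaves the adjacent central 3′-OMe by chelation, while the non-chelated 2′-OMe, the ring C ether and C3 are unaffected.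

**Compound list**

1 | 2,3-dimethoxyphenol | COc1cccc(O)c1OC | starting material
2 | prenyl bromide (1-bromo-3-methylbut-2-ene) | CC(C)=CCBr | starting material
3 | 1,2-dimethoxy-3-[(3-methylbut-2-en-1-yl)oxy]benzene | COc1cccc(OCC=C(C)C)c1OC | intermediate
4 | 2,3-dimethoxy-6-(2-methylbut-3-en-2-yl)cyclohexa-2,4-dien-1-one (racemic ortho-dienone, not isolated) | C=CC(C)(C)C1C=CC(OC)=C(OC)C1=O | intermediate
5 | 2,3-dimethoxy-6-(2-methylbut-3-en-2-yl)phenol | C=CC(C)(C)c1ccc(OC)c(OC)c1O | intermediate
6 | 1,2-dimethoxy-3-(methoxymethoxy)-4-(2-methylbut-3-en-2-yl)benzene | C=CC(C)(C)c1ccc(OC)c(OC)c1OCOC | intermediate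
7 | 3-(benzyloxy)phenol | Oc1cccc(OCc2ccccc2)c1 | starting material
8 | (S)-epichlorohydrin, (2S)-2-(chloromethyl)oxirane | ClC[C@@H]1CO1 | starting material
9 | (2S)-1-[3-(benzyloxy)phenoxy]-3-chloropropan-2-ol (not isolated) | ClC[C@@H](O)COc1cccc(OCc2ccccc2)c1 | intermediate
10 | (2R)-2-{[3-(benzyloxy)phenoxy]methyl}oxirane | c1ccc(COc2cccc(OC[C@H]3CO3)c2)cc1 | intermediate
11 | [2,3-dimethoxy-4-(methoxymethoxy)-5-(2-methylbut-3-en-2-yl)phenyl]lithium (not isolated) | [Li]c1cc(C(C)(C)C=C)c(OCOC)c(OC)c1OC | intermediate
12 | (2R)-1-[3-(benzyloxy)phenoxy]-3-[2,3-dimethoxy-4-(methoxymethoxy)-5-(2-methylbut-3-en-2-yl)phenyl]propan-2-ol | O[C@H](Cc1cc(C(C)(C)C=C)c(OCOC)c(OC)c1OC)COc1cccc(OCc2ccccc2)c1 | intermediate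
13 | triphenylphosphonium triflate carrying the (2R)-alkoxy group of 12 on phosphorus (not isolated) | c1ccccc1[P+](c1ccccc1)(c1ccccc1)O[C@H](Cc1cc(C(C)(C)C=C)c(OCOC)c(OC)c1OC)COc1cccc(OCc2ccccc2)c1.[O-]S(=O)(=O)C(F)(F)F | intermediate
14 | phenonium triflate: ring B spiro-fused through C1′ to a cyclopropane made of C1′, the former ArCH2 carbon and the inverted carbinol carbon (R, bearing the CH2O–ring A chain); charge delocalised over ring B and drawn on the 4′-oxygen; spiro carbon not defined (not isolated) | COC[O+]=C1C(C(C)(C)C=C)=CC2(C[C@H]2COc2cccc(OCc3ccccc3)c2)C(OC)=C1OC.[O-]S(=O)(=O)C(F)(F)F | intermediate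
15 | (3R)-7-(benzyloxy)-3-[2,3-dimethoxy-4-(methoxymethoxy)-5-(2-methylbut-3-en-2-yl)phenyl]chromane | C=CC(C)(C)c1cc([C@@H]2COc3cc(OCc4ccccc4)ccc3C2)c(OC)c(OC)c1OCOC | intermediate
16 | (3R)-3-[3,4-dihydroxy-2-methoxy-5-(2-methylbut-3-en-2-yl)phenyl]chroman-7-ol | C=CC(C)(C)c1cc([C@@H]2COc3cc(O)ccc3C2)c(OC)c(O)c1O | target

**Step count**

Total: 7 steps. Longest linear sequence: 6 steps (steps 1, 2, 3, 5, 6, 7); step 4 is the one-step side branch.

**Three steps most likely to fail**

Step 6 (the proposed cascade). Four failure modes are foreseeable: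
- Ring B may be oxidised at the anode in competition with PPh3.
- The out-of-plane 2′-OMe oxygen may displace Ph3P=O instead of the ring carbon, ending in an O-demethylated 2-(aryloxymethyl)dihydrobenzofuran.
- Ring A may attack the substituted cyclopropane carbon (5-exo), giving a 3-benzyl-dihydrobenzofuran.
- The PPh3 radical cation may add to the alkene once the alcohol is consumed.

None of these side paths can invert C3, so they cost yield, not enantiopurity. The fallback uses only known reaction types and sets out from glycidyl ether 10. AuCl3 (2.5 mol %)/AgOTf (7.5 mol %) in ClCH2CH2Cl at 50 °C effects the known 6-endo epoxy-arene cyclialkylation to (3R)-7-(benzyloxy)chroman-3-ol F1, with the stereocentre untouched. TsCl in pyridine gives (3R)-7-(benzyloxy)chroman-3-yl 4-methylbenzenesulfonate F2. Aryllithium 11 (2.2 equiv, made from 6 as in step 5) and CuI (1.1 equiv) give lithium bis[2,3-dimethoxy-4-(methoxymethoxy)-5-(2-methylbut-3-en-2-yl)phenyl]cuprate F3. This displaces the secondary tosylate in Et2O/THF at −20 → 0 °C with inversion (cuprate SN2) and comes back to the route at 15 with the same (3R) configuration. Step 5 and compound 12 are then not needed.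

Step 7 (triple dealkylation). Excess BCl3 may also cleave the hindered 2′-OMe, the 3′-OMe may survive if the mixture is kept too cold, and HCl formed on quenching could close the freed 4′-OH onto the dimethylallyl group. The fallback sets out from 15 and replaces Lewis-acid demethylation by an oxidative one. HCl (1 M) in MeOH at 40 °C removes only the MOM group to give (3R)-7-(benzyloxy)-3-[4-hydroxy-2,3-dimethoxy-5-(2-methylbut-3-en-2-yl)phenyl]chromane F4. IBX (2-iodoxybenzoic acid) in DMF at rt converts this ortho-methoxyphenol with loss of methanol into 4-[(3R)-7-(benzyloxy)chroman-3-yl]-3-methoxy-6-(2-methylbut-3-en-2-yl)cyclohexa-3,5-diene-1,2-dione F5. Na2S2O4 in aqueous THF reduces the ortho-quinone to 4-[(3R)-7-(benzyloxy)chroman-3-yl]-3-methoxy-6-(2-methylbut-3-en-2-yl)benzene-1,2-diol F6. BCl3/C6HMe5 at −78 °C for 30 min with a cold quench then removes only the benzyl group and comes back to the route at 16.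

Step 2 (Claisen rearrangement). At 185 °C the product can go on to the abnormal Claisen isomer, cyclise to a trimethylcoumaran, or form some para-prenyl phenol through the dienone. The fallback sets out from 1 and installs the group by cross-coupling. NBS with catalytic i-Pr2NH in CH2Cl2 brominates ortho to the hydroxyl to give 6-bromo-2,3-dimethoxyphenol F7. A Suzuki–Miyaura coupling with prenylboronic acid pinacol ester (Pd(OAc)2, a bulky biaryl dialkylphosphine ligand chosen for branched selectivity, K3PO4, THF/H2O, 40 °C) joins the arene to the tertiary allyl terminus and comes back to the route at 5.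

**Further compounds**

F1 | step 6 | (3R)-7-(benzyloxy)chroman-3-ol | O[C@H]1COc2cc(OCc3ccccc3)ccc2C1
F2 | step 6 | (3R)-7-(benzyloxy)chroman-3-yl 4-methylbenzenesulfonate | Cc1ccc(cc1)S(=O)(=O)O[C@H]1COc2cc(OCc3ccccc3)ccc2C1
F3 | step 6 | lithium bis[2,3-dimethoxy-4-(methoxymethoxy)-5-(2-methylbut-3-en-2-yl)phenyl]cuprate | [Li+].COCOc1c(C(C)(C)C=C)cc([Cu-]c2cc(C(C)(C)C=C)c(OCOC)c(OC)c2OC)c(OC)c1OC
F4 | step 7 | (3R)-7-(benzyloxy)-3-[4-hydroxy-2,3-dimethoxy-5-(2-methylbut-3-en-2-yl)phenyl]chromane | C=CC(C)(C)c1cc([C@@H]2COc3cc(OCc4ccccc4)ccc3C2)c(OC)c(OC)c1O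
F5 | step 7 | 4-[(3R)-7-(benzyloxy)chroman-3-yl]-3-methoxy-6-(2-methylbut-3-en-2-yl)cyclohexa-3,5-diene-1,2-dione | C=CC(C)(C)C1=CC([C@@H]2COc3cc(OCc4ccccc4)ccc3C2)=C(OC)C(=O)C1=O
F6 | step 7 | 4-[(3R)-7-(benzyloxy)chroman-3-yl]-3-methoxy-6-(2-methylbut-3-en-2-yl)benzene-1,2-diol | C=CC(C)(C)c1cc([C@@H]2COc3cc(OCc4ccccc4)ccc3C2)c(OC)c(O)c1O
F7 | step 2 | 6-bromo-2,3-dimethoxyphenol | COc1ccc(Br)c(O)c1OC
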